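**Retrosynthetic overview**
- Albanin A ← removal of four O-allyl groups from a fully O-allylated 3-prenylflavone under neutral palladium catalysis, so the prenyl group never meets strong acid.
- Ring C (the pyranone) is the only ring formed and is closed last, by cyclodehydration of a 2-prenyl-1,3-diketone (ring A phenol onto the ring B carbonyl); rings A and B are bought as arenes.
- The C-3 prenyl group ← C-alkylation of the 1,3-diketone with prenyl bromide.
- Key C–C bond (future C2–C3) ← intermolecular crossed Claisen condensation of a ring A acetophenone enolate with a ring B methyl benzoate.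
- Both fragments ← O-allylation of 2,4,6-trihydroxyacetophenone and of methyl 2,4-dihydroxybenzoate.

Assumption: the target SMILES contains no stereocentre and the molecule is achiral, so there is no enantiomer to select and the route needs no stereocontrol.

**Step 1**
Reactants: 1 2,4,6-trihydroxyacetophenone
Product: 2 1-[2,4-bis(allyloxy)-6-hydroxyphenyl]ethanone
Conditions: allyl bromide (2.1 equiv), K2CO3 (2.2 equiv), acetone, reflux, 6 h
Reagents that add atoms: allyl bromide, C=CCBr
Why: Williamson ether synthesis in which the para hydroxyl and one ortho hydroxyl are alkylated, while the second ortho hydroxyl, hydrogen-bonded to the acetyl carbonyl, is the least nucleophilic and stays free for the later ring closure.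

**Step 2**
Reactants: 3 methyl 2,4-dihydroxybenzoate
Product: 4 methyl 2,4-bis(allyloxy)benzoate
Conditions: allyl bromide (3 equiv), K2CO3 (4 equiv), DMF, 60 °C, 12 h
Reagents that add atoms: allyl bromide, C=CCBr
Why: Williamson ether synthesis under forcing conditions (excess reagent, DMF, heat) that also alkylates the chelated 2-hydroxyl, giving a non-enolisable ester whose allyl ethers tolerate strong base and mild acid.

**Step 3**
Reactants: 2 1-[2,4-bis(allyloxy)-6-hydroxyphenyl]ethanone; 4 methyl 2,4-bis(allyloxy)benzoate
Product: 5 1-[2,4-bis(allyloxy)-6-hydroxyphenyl]-3-[2,4-bis(allyloxy)phenyl]propane-1,3-dione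
Conditions: LiN(SiMe3)2 (4 equiv), THF, −78 °C, 1 h; then 4 (1.2 equiv), −78 °C → rt (45 °C if slow); cold 1 M aq. HCl quench
Reagents that add atoms: none
Why: Intermolecular crossed Claisen condensation in which the phenoxide/enolate dianion of 2 adds to the non-enolisable ester 4 and expels methoxide, driven to completion by irreversible deprotonation of the 1,3-diketone product by the excess amide base.

**Step 4**
Reactants: 5 1-[2,4-bis(allyloxy)-6-hydroxyphenyl]-3-[2,4-bis(allyloxy)phenyl]propane-1,3-dione; 6 prenyl bromide (1-bromo-3-methylbut-2-ene, 1.05 equiv)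
Product: 7 1-[2,4-bis(allyloxy)-6-hydroxyphenyl]-3-[2,4-bis(allyloxy)phenyl]-2-(3-methylbut-2-en-1-yl)propane-1,3-dione (racemic)
Conditions: K2CO3 (1.3 equiv), acetone, rt → 50 °C, 8 h
Reagents that add atoms: none
Why: SN2 C-alkylation of the stabilised 1,3-diketone enolate (the most acidic site, ahead of the chelated phenol) by the soft allylic bromide; the new stereocentre is formed racemic and is erased in step 5, and any material that has already closed to the hemiketal converges there too.

**Step 5**
Reactants: 7 1-[2,4-bis(allyloxy)-6-hydroxyphenyl]-3-[2,4-bis(allyloxy)phenyl]-2-(3-methylbut-2-en-1-yl)propane-1,3-dione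
Product: 9 5,7-bis(allyloxy)-2-[2,4-bis(allyloxy)phenyl]-3-(3-methylbut-2-en-1-yl)-4H-chromen-4-one, via cyclic hemiketal 8 (not isolated)
Conditions: HCl (0.5 equiv, as 0.5 M solution in MeOH), MeOH–THF 2:1, 45 °C, 2–4 h
Reagents that add atoms: none
Why: Acid-catalysed cyclodehydration of an o-hydroxyaryl 1,3-diketone, in which the only free phenol (ring A) adds to the ring B ketone and the resulting 2-hydroxychromanone (a racemic diastereomer mixture) loses water to the conjugated pyranone, so the regiochemistry is fixed and the dilute methanolic acid leaves the allyl ethers and the prenyl alkene alone.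

**Step 6**
Reactants: 9 5,7-bis(allyloxy)-2-[2,4-bis(allyloxy)phenyl]-3-(3-methylbut-2-en-1-yl)-4H-chromen-4-one
Product: 10 Albanin A, 2-(2,4-dihydroxyphenyl)-5,7-dihydroxy-3-(3-methylbut-2-en-1-yl)-4H-chromen-4-one
Conditions: Pd(PPh3)4 (5 mol %), morpholine (12 equiv), degassed THF, rt → 40 °C, argon
Reagents that add atoms: none
Why: Tsuji–Trost-type deallylation in which zerovalent palladium ionises each aryl allyl ether to a π-allyl complex and a phenoxide and morpholine traps the allyl unit, under neutral conditions that cannot touch the C-bound prenyl group because it carries no leaving group.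

**Compound list**
1 | 2,4,6-trihydroxyacetophenone | CC(=O)c1c(O)cc(O)cc1O | starting material
2 | 1-[2,4-bis(allyloxy)-6-hydroxyphenyl]ethanone | CC(=O)c1c(O)cc(OCC=C)cc1OCC=C | intermediate
3 | methyl 2,4-dihydroxybenzoate | COC(=O)c1ccc(O)cc1O | starting material
4 | methyl 2,4-bis(allyloxy)benzoate | COC(=O)c1ccc(OCC=C)cc1OCC=C | intermediate
5 | 1-[2,4-bis(allyloxy)-6-hydroxyphenyl]-3-[2,4-bis(allyloxy)phenyl]propane-1,3-dione (mainly enolised) | O=C(CC(=O)c1ccc(OCC=C)cc1OCC=C)c1c(O)cc(OCC=C)cc1OCC=C | intermediate
6 | prenyl bromide (1-bromo-3-methylbut-2-ene) | CC(C)=CCBr | starting material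
7 | 1-[2,4-bis(allyloxy)-6-hydroxyphenyl]-3-[2,4-bis(allyloxy)phenyl]-2-(3-methylbut-2-en-1-yl)propane-1,3-dione, racemic | CC(C)=CCC(C(=O)c1ccc(OCC=C)cc1OCC=C)C(=O)c1c(O)cc(OCC=C)cc1OCC=C | intermediate
8 | 5,7-bis(allyloxy)-2-[2,4-bis(allyloxy)phenyl]-2-hydroxy-3-(3-methylbut-2-en-1-yl)chroman-4-one, cyclic hemiketal, racemic diastereomer mixture, not isolated | CC(C)=CCC1C(=O)c2c(OCC=C)cc(OCC=C)cc2OC1(O)c1ccc(OCC=C)cc1OCC=C | intermediate
9 | 5,7-bis(allyloxy)-2-[2,4-bis(allyloxy)phenyl]-3-(3-methylbut-2-en-1-yl)-4H-chromen-4-one | CC(C)=CCc1c(-c2ccc(OCC=C)cc2OCC=C)oc2cc(OCC=C)cc(OCC=C)c2c1=O | intermediate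
10 | Albanin A, 2-(2,4-dihydroxyphenyl)-5,7-dihydroxy-3-(3-methylbut-2-en-1-yl)-4H-chromen-4-one, achiral | CC(C)=CCc1c(-c2ccc(O)cc2O)oc2cc(O)cc(O)c2c1=O | target

**Totals**
Total step count: 6. Longest linear sequence: 5 steps (steps 1, 3, 4, 5, 6; the ring B branch through step 2 is equally long).

**Steps most likely to fail, with fallbacks**

Step 3 (crossed Claisen condensation). The ester 4 is electron-rich and ortho-substituted, so addition of the dianion may be slow or incomplete. The fallback sets out from 4 (with 2 as partner) and comes back at 5. Ester 4 is saponified (LiOH, THF–MeOH–H2O, 50 °C, then HCl) to 2,4-bis(allyloxy)benzoic acid F1. The free phenol of 2 is esterified with this acid (EDC·HCl, DMAP, CH2Cl2, rt) to give 2-acetyl-3,5-bis(allyloxy)phenyl 2,4-bis(allyloxy)benzoate F2. Treatment with KOtBu in THF at rt then moves the aroyl group from oxygen to the acetyl carbon (Baker–Venkataraman rearrangement), which makes the same C–C bond intramolecularly and delivers 5.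

Step 4 (C-prenylation of the diketone). O-alkylation of the enol or the phenol, or double alkylation, may compete. The fallback sets out from 2 and comes back at 7, with the prenyl group installed before the condensation. The dianion of 2 (LiN(iPr)2, 2.2 equiv, THF, −78 °C) is alkylated at carbon with 6 to give 1-[2,4-bis(allyloxy)-6-hydroxyphenyl]-5-methylhex-4-en-1-one F3. The dianion of this ketone (LiN(SiMe3)2, 4 equiv, THF, −78 °C → rt) is then acylated with ester 4 in the same Claisen manner, giving 7 directly with no ambiguity between C- and O-alkylation.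

Step 5 (cyclodehydration with the prenyl group present). Acid may add to the prenyl alkene or close it onto the enol oxygen to a dimethyldihydropyran. The fallback sets out from 5 and comes back at 9, with the order of ring closure and prenylation reversed. The unprenylated diketone 5 is cyclodehydrated under standard stronger acid (cat. H2SO4, AcOH, 80 °C), which is safe because no prenyl group is present, to give 5,7-bis(allyloxy)-2-[2,4-bis(allyloxy)phenyl]-4H-chromen-4-one F4. This flavone is deprotonated at C-3 (LiN(iPr)2, THF, −78 °C) and the 3-lithioflavone is alkylated with 6 to give 9.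

**Further compounds**
F1 | step 3 | 2,4-bis(allyloxy)benzoic acid | OC(=O)c1ccc(OCC=C)cc1OCC=C
F2 | step 3 | 2-acetyl-3,5-bis(allyloxy)phenyl 2,4-bis(allyloxy)benzoate | CC(=O)c1c(OC(=O)c2ccc(OCC=C)cc2OCC=C)cc(OCC=C)cc1OCC=C
F3 | step 4 | 1-[2,4-bis(allyloxy)-6-hydroxyphenyl]-5-methylhex-4-en-1-one | CC(C)=CCCC(=O)c1c(O)cc(OCC=C)cc1OCC=C
F4 | step 5 | 5,7-bis(allyloxy)-2-[2,4-bis(allyloxy)phenyl]-4H-chromen-4-one | O=c1cc(-c2ccc(OCC=C)cc2OCC=C)oc2cc(OCC=C)cc(OCC=C)c12
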